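**Assumption:** the target contains no stereocentre (it is achiral), so "single enantiomer" is met trivially; the only stereo-element on the route is an E-alkene that is hydrogenated away.

## Retrosynthetic overview

1. Target ⇐ one-pot hydrogenation (C=C saturation and cleavage of two O-benzyl groups) of the octadecyl (E)-2,4-bis(benzyloxy)-3-methoxycinnamate.
2. Cinnamate ⇐ key C–C bond: aldol-type Knoevenagel–Doebner condensation of 2,4-bis(benzyloxy)-3-methoxybenzaldehyde with octadecyl hydrogen malonate, with decarboxylation.
3. Aldehyde ⇐ Vilsmeier–Haack formylation of 1,3-bis(benzyloxy)-2-methoxybenzene ⇐ double benzylation of 2-methoxyresorcinol. Half-ester ⇐ Meldrum's acid + octadecan-1-ol.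
4. No ring is formed: the only ring of the target, the benzene ring, is bought intact in 2-methoxyresorcinol.

## Route

**Step 1**
Reactants: 1 2-methoxybenzene-1,3-diol (2-methoxyresorcinol); 2 benzyl bromide
Product: 3 1,3-bis(benzyloxy)-2-methoxybenzene
Conditions: BnBr (2.3 equiv), K2CO3 (3 equiv), DMF, 60 °C, 6 h
Reagents that add atoms: benzyl bromide, BrCc1ccccc1
Why: Williamson ether synthesis, in which both phenoxides are alkylated by the reactive benzylic bromide in an SN2 reaction, and no stereocentre is involved.

**Step 2**
Reactants: 3 1,3-bis(benzyloxy)-2-methoxybenzene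
Product: 5 2,4-bis(benzyloxy)-3-methoxybenzaldehyde, via aryliminium dichlorophosphate 4 (not isolated)
Conditions: POCl3 (1.5 equiv), DMF, 0 → 75 °C, 4 h; then ice/H2O, aq NaOH to pH 8
Reagents that add atoms: DMF, CN(C)C=O (formyl carbon); water, O (carbonyl oxygen, on hydrolysis of 4)
Why: Vilsmeier–Haack formylation goes to C4, the only position activated by one benzyloxy group in para and the other in ortho (C5 is only para to the flanked, twisted methoxy group), the same selectivity that turns 1,2,3-trimethoxybenzene into 2,3,4-trimethoxybenzaldehyde.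

**Step 3**
Reactants: 6 Meldrum's acid (2,2-dimethyl-1,3-dioxane-4,6-dione); 7 octadecan-1-ol
Product: 8 octadecyl hydrogen malonate (3-(octadecyloxy)-3-oxopropanoic acid)
Conditions: toluene, reflux (110 °C), 4 h
Reagents that add atoms: none
Why: Thermal alcoholysis (ring-opening acylation) of Meldrum's acid by the primary alcohol expels acetone and gives the malonic half-ester cleanly, with no diester formation.

**Step 4**
Reactants: 5 2,4-bis(benzyloxy)-3-methoxybenzaldehyde; 8 octadecyl hydrogen malonate (1.3 equiv)
Product: 11 octadecyl (E)-3-[2,4-bis(benzyloxy)-3-methoxyphenyl]prop-2-enoate, via aldol adduct 9 (not isolated), via arylidenemalonate half-ester 10 (not isolated)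
Conditions: pyridine, piperidine (0.1 equiv), 90 °C, 8 h
Reagents that add atoms: none
Why: Knoevenagel–Doebner condensation, in which aldol-type addition of the malonate half-ester to the aldehyde, dehydration and pyridine-promoted decarboxylation give the thermodynamically favoured E-cinnamate, while the benzyl ether on the ortho oxygen blocks the competing coumarin ring closure.

**Step 5**
Reactants: 11 octadecyl (E)-3-[2,4-bis(benzyloxy)-3-methoxyphenyl]prop-2-enoate
Product: 12 octadecyl 3-(2,4-dihydroxy-3-methoxyphenyl)propanoate (target)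
Conditions: H2 (1 atm), 10% Pd/C, EtOAc/THF 1:1, rt, 12 h; filter through Celite, concentrate below 35 °C
Reagents that add atoms: none
Why: Heterogeneous catalytic hydrogenation saturates the conjugated alkene and hydrogenolyses both aryl benzyl ethers in one neutral operation that leaves the alkyl ester and the aryl methyl ether untouched, and no stereocentre is created.

## Compound list

1 | 2-methoxybenzene-1,3-diol (2-methoxyresorcinol) | COc1c(O)cccc1O | starting material
2 | benzyl bromide | BrCc1ccccc1 | starting material
3 | 1,3-bis(benzyloxy)-2-methoxybenzene | COc1c(OCc2ccccc2)cccc1OCc1ccccc1 | intermediate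
4 | N-[[2,4-bis(benzyloxy)-3-methoxyphenyl]methylidene]-N-methylmethanaminium dichlorophosphate | C[N+](C)=Cc1ccc(OCc2ccccc2)c(OC)c1OCc1ccccc1.[O-]P(Cl)(Cl)=O | intermediate (not isolated)
5 | 2,4-bis(benzyloxy)-3-methoxybenzaldehyde | O=Cc1ccc(OCc2ccccc2)c(OC)c1OCc1ccccc1 | intermediate
6 | Meldrum's acid (2,2-dimethyl-1,3-dioxane-4,6-dione) | CC1(C)OC(=O)CC(=O)O1 | starting material
7 | octadecan-1-ol | CCCCCCCCCCCCCCCCCCO | starting material
8 | octadecyl hydrogen malonate | CCCCCCCCCCCCCCCCCCOC(=O)CC(O)=O | intermediate
9 | octadecyl hydrogen 2-[[2,4-bis(benzyloxy)-3-methoxyphenyl](hydroxy)methyl]malonate (aldol adduct, mixture of stereoisomers) | CCCCCCCCCCCCCCCCCCOC(=O)C(C(O)=O)C(O)c1ccc(OCc2ccccc2)c(OC)c1OCc1ccccc1 | intermediate (not isolated)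
10 | octadecyl hydrogen 2-[[2,4-bis(benzyloxy)-3-methoxyphenyl]methylidene]malonate (alkene geometry not defined) | CCCCCCCCCCCCCCCCCCOC(=O)C(C(O)=O)=Cc1ccc(OCc2ccccc2)c(OC)c1OCc1ccccc1 | intermediate (not isolated)
11 | octadecyl (E)-3-[2,4-bis(benzyloxy)-3-methoxyphenyl]prop-2-enoate | CCCCCCCCCCCCCCCCCCOC(=O)/C=C/c1ccc(OCc2ccccc2)c(OC)c1OCc1ccccc1 | intermediate
12 | octadecyl 3-(2,4-dihydroxy-3-methoxyphenyl)propanoate | CCCCCCCCCCCCCCCCCCOC(=O)CCc1ccc(O)c(OC)c1O | target

## Summary

Total step count: 5.
Longest linear sequence: 4 steps (steps 1, 2, 4, 5 from 2-methoxyresorcinol); step 3 is a one-step side branch.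

## Steps most likely to fail, with fallbacks

**Step 2 (formylation).** The risks are partial loss of a benzyl group under the hot acidic Vilsmeier conditions and sluggish reaction of the moderately activated ring. The fallback sets out from 3 and comes back at 5. Electrophilic bromination of 3 with NBS in MeCN at 0 °C goes to the same doubly activated position and gives 1,3-bis(benzyloxy)-4-bromo-2-methoxybenzene F1. Bromine–lithium exchange with n-BuLi in THF at −78 °C gives [2,4-bis(benzyloxy)-3-methoxyphenyl]lithium F2. This is quenched with DMF and worked up with aqueous NH4Cl to give aldehyde 5.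

**Step 4 (decarboxylative condensation with the half-ester).** The aldehyde is electron-rich and ortho-substituted, so conversion may be slow and decarboxylation of 10 incomplete. The fallback sets out from 5 and comes back at 11. Doebner condensation of 5 with malonic acid (pyridine, piperidine catalyst, 100 °C) passes through 2-[[2,4-bis(benzyloxy)-3-methoxyphenyl]methylidene]malonic acid F3, which loses CO2 in the flask. The product is (E)-3-[2,4-bis(benzyloxy)-3-methoxyphenyl]prop-2-enoic acid F4, isolated by acidification and crystallisation. Steglich esterification of this acid with octadecan-1-ol 7 (DCC, catalytic DMAP, CH2Cl2, rt) gives 11.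

**Step 5 (global hydrogenation).** The risks are incomplete cleavage of the hindered benzyl ether next to the side chain, poor solubility of the waxy ester, and lactonisation of the ortho-hydroxy ester on an acidic catalyst batch. The fallback sets out from 11 and comes back at 12. Homogeneous hydrogenation of 11 with H2 (3 atm) and RhCl(PPh3)3 in toluene/THF at 40 °C reduces only the alkene and gives octadecyl 3-[2,4-bis(benzyloxy)-3-methoxyphenyl]propanoate F5. The benzyl ethers are then removed without hydrogen by BCl3 (3 equiv) with pentamethylbenzene as cation scavenger in CH2Cl2 at −78 °C, followed by a cold aqueous NaHCO3 quench. This temperature spares the methyl ether and the ester and gives 12.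

## Further compounds

F1 | step 2 | 1,3-bis(benzyloxy)-4-bromo-2-methoxybenzene | COc1c(OCc2ccccc2)ccc(Br)c1OCc1ccccc1
F2 | step 2 | [2,4-bis(benzyloxy)-3-methoxyphenyl]lithium | [Li]c1ccc(OCc2ccccc2)c(OC)c1OCc1ccccc1
F3 | step 4 | 2-[[2,4-bis(benzyloxy)-3-methoxyphenyl]methylidene]malonic acid | OC(=O)C(=Cc1ccc(OCc2ccccc2)c(OC)c1OCc1ccccc1)C(O)=O
F4 | step 4 | (E)-3-[2,4-bis(benzyloxy)-3-methoxyphenyl]prop-2-enoic acid | OC(=O)/C=C/c1ccc(OCc2ccccc2)c(OC)c1OCc1ccccc1
F5 | step 5 | octadecyl 3-[2,4-bis(benzyloxy)-3-methoxyphenyl]propanoate | CCCCCCCCCCCCCCCCCCOC(=O)CCc1ccc(OCc2ccccc2)c(OC)c1OCc1ccccc1
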